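**Plan**

- Numbering: C1 = CH(OAc), C2 = CH(OBz), C3=C4, C5 = oxirane CH, C6 = quaternary oxirane carbon, C7 = CH2OBz. The enabling feature is that C6 carries both the oxirane oxygen and the C7–O bond, so the fused C5–C6 oxirane of the 7-oxabicyclo[4.1.0]heptene is the Payne isomer of a C6–C7 spiro-oxirane with a free hydroxyl on C5.
- Retrosynthetic cuts, in order: the three ester C–O bonds; the C6–O5 bond of the fused oxirane (epoxide transposition, oxygen returned to C6/C7); the spiro-oxirane (epoxidation of C6=C7); C3=C4 (ring-closing metathesis); C1–C6 (vinylmagnesium addition to an aldehyde).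
- Forward: fragment 1 (C4–C7, from acrolein and vinylmagnesium bromide) and fragment 2 (C1–C3, from (R)-but-3-ene-1,2-diol) are joined at C1–C6, the carbocycle is closed at C3=C4, the spiro-oxirane is built on C6=C7, the rearrangement closes the fused oxirane, and three acylations finish.
- Stereochemistry: C2 comes from the chiral pool, C5 from a Sharpless kinetic resolution, C1 from Cram-chelate addition and the spiro centre from O1–H-directed epoxidation. C6 of the target is set by SN2 inversion in the rearrangement, with C5 untouched.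
- Protection: O2 as DMB ether, O5 as TBS ether, O1 as PMB ether. The PMB group is put on before the rearrangement so that O5 is the only free hydroxyl and the new oxirane cannot migrate on towards C1.

Key step: step 13

Assumption: in step 3 the bromo-substituted alkene is taken to be inert to the titanium tartrate/t-BuOOH system, and the usual sense of the Sharpless kinetic resolution is taken to hold for 5 (L-(+)-tartrate consumes the (R)-alcohol).

**Route**

Step 1
Reactants: 1 acrolein
Product: 3 2-bromoprop-2-enal (2-bromoacrolein), via 2,3-dibromopropanal 2 (not isolated)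
Conditions: Br2, CH2Cl2, −78 °C; then Et3N, −78 to 0 °C; used as a cold solution
Reagents that add atoms: bromine, BrBr
Why: Bromination of the enal C=C bond followed by amine-induced dehydrobromination of the α,β-dibromide is the standard way to the α-bromo enal.

Step 2
Reactants: 3 2-bromoacrolein; 4 vinylmagnesium bromide
Product: 5 racemic 2-bromopenta-1,4-dien-3-ol
Conditions: THF, −78 °C; aq. NH4Cl
Reagents that add atoms: none
Why: Grignard 1,2-addition to the enal carbonyl at low temperature gives the bis-allylic carbinol; no stereocontrol is sought at this stage.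

Step 3
Reactants: 5 racemic 2-bromopenta-1,4-dien-3-ol
Product: 6 (3S)-2-bromopenta-1,4-dien-3-ol (the unreacted enantiomer, at most half of 5)
Conditions: Ti(Oi-Pr)4 (15 mol %), L-(+)-diisopropyl tartrate (20 mol %), t-BuOOH (0.6 equiv), 4 Å molecular sieves, CH2Cl2, −20 °C
Reagents that add atoms: none
Why: In this Sharpless kinetic resolution the titanium tartrate should epoxidise the unsubstituted vinyl group of the (R)-alcohol much faster, while the electron-poor bromoalkene stays untouched, so the (S)-alcohol that becomes C5 is recovered after slightly more than half conversion.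

Step 4
Reactants: 6 (3S)-2-bromopenta-1,4-dien-3-ol
Product: 7 {[(3S)-2-bromopenta-1,4-dien-3-yl]oxy}(tert-butyl)dimethylsilane
Conditions: TBSCl, imidazole, DMF, 0 °C to rt
Reagents that add atoms: tert-butyldimethylsilyl chloride, CC(C)(C)[Si](C)(C)Cl
Why: Imidazole-promoted silylation masks O5 so that the vinyl bromide can be metalated and O5 cannot direct the later epoxidation.

Step 5
Reactants: 8 (2R)-but-3-ene-1,2-diol
Product: 9 (4R)-2-(3,4-dimethoxyphenyl)-4-ethenyl-1,3-dioxolane (both epimers at the acetal carbon)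
Conditions: 3,4-dimethoxybenzaldehyde dimethyl acetal, PPTS (cat.), CH2Cl2, rt
Reagents that add atoms: 3,4-dimethoxybenzaldehyde dimethyl acetal, COC(OC)c1ccc(OC)c(OC)c1
Why: Acid-catalysed transacetalisation of the 1,2-diol; the acetal centre forms as a mixture, which is of no consequence because it is removed in step 6.

Step 6
Reactants: 9 the dioxolane
Product: 10 (2R)-2-[(3,4-dimethoxybenzyl)oxy]but-3-en-1-ol
Conditions: i-Bu2AlH, CH2Cl2, −78 to 0 °C; aq. potassium sodium tartrate
Reagents that add atoms: none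
Why: Regioselective reductive opening of the benzylidene acetal: aluminium binds the less hindered primary oxygen, that C–O bond breaks and hydride adds to the oxocarbenium ion, so the DMB group stays on the secondary oxygen.

Step 7
Reactants: 10 (2R)-2-[(3,4-dimethoxybenzyl)oxy]but-3-en-1-ol
Product: 11 (2R)-2-[(3,4-dimethoxybenzyl)oxy]but-3-enal
Conditions: Dess–Martin periodinane, NaHCO3, CH2Cl2, 0 °C; filtered cold and used at once
Reagents that add atoms: none
Why: Dess–Martin oxidation under buffered, non-basic conditions should give the α-alkoxy β,γ-unsaturated aldehyde without epimerisation at C2 or migration of the double bond.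

Step 8
Reactants: 7 the (S)-bromodiene silyl ether; 11 the (R)-aldehyde
Product: 14 (3R,4R,6S)-6-[(tert-butyldimethylsilyl)oxy]-3-[(3,4-dimethoxybenzyl)oxy]-5-methylideneocta-1,7-dien-4-ol, via dienyllithium 12 (not isolated), via dienylmagnesium bromide 13 (not isolated)
Conditions: 7, t-BuLi (2.1 equiv), Et2O, −78 °C; MgBr2·OEt2, −78 °C; then 11 precomplexed with MgBr2·OEt2 in CH2Cl2, −78 °C; aq. NH4Cl
Reagents that add atoms: none
Why: Bromine–lithium exchange and transmetalation give the vinylmagnesium reagent, which adds under Cram-chelate control: magnesium bridges the carbonyl oxygen and the DMB ether oxygen and the nucleophile enters past the small α-hydrogen, so the syn (4R) alcohol should form (O1 trans to O2 in the later ring).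

Step 9
Reactants: 14 the triene alcohol
Product: 15 (1R,2R,5S)-5-[(tert-butyldimethylsilyl)oxy]-2-[(3,4-dimethoxybenzyl)oxy]-6-methylidenecyclohex-3-en-1-ol
Conditions: second-generation Grubbs catalyst, (H2IMes)(PCy3)Cl2Ru=CHPh (5 mol %), CH2Cl2 (0.005 M), 40 °C
Reagents that add atoms: none
Why: Ring-closing metathesis of the two monosubstituted vinyl groups of the 1,7-diene closes the six-membered ring at C3=C4 with loss of ethene; the 1,1-disubstituted C6=C7 bond could only give strained small rings and should stay.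

Step 10
Reactants: 15 the methylidenecyclohexenol
Product: 16 (3S,4S,5R,8S)-8-[(tert-butyldimethylsilyl)oxy]-5-[(3,4-dimethoxybenzyl)oxy]-1-oxaspiro[2.5]oct-6-en-4-ol (spiro oxygen on the face of O1)
Conditions: VO(acac)2 (5 mol %), t-BuOOH (1.5 equiv, decane), CH2Cl2, 0 °C to rt
Reagents that add atoms: tert-butyl hydroperoxide, CC(C)(C)OO
Why: In this hydroxyl-directed epoxidation the vanadium alkoxide of O1 delivers the peroxide oxygen to the allylic C6=C7 bond on the face that carries O1, which sets the spiro centre; the ring alkene is only homoallylic to O1 and flanked by two C–O bonds, and the silylated O5 cannot direct.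

Step 11
Reactants: 16 the spiro-epoxy alcohol
Product: 17 tert-butyl{[(3S,4S,7R,8S)-7-[(3,4-dimethoxybenzyl)oxy]-8-[(4-methoxybenzyl)oxy]-1-oxaspiro[2.5]oct-5-en-4-yl]oxy}dimethylsilane
Conditions: NaH, 4-methoxybenzyl chloride, n-Bu4NI (cat.), DMF, 0 °C to rt
Reagents that add atoms: 4-methoxybenzyl chloride, COc1ccc(CCl)cc1
Why: Williamson etherification caps O1; the O1 alkoxide lies on the same face as the spiro C6–O bond and so cannot open the oxirane, and the PMB ether later prevents any involvement of O1 in step 13.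

Step 12
Reactants: 17 the fully protected spiro-epoxide
Product: 18 (3R,4S,7R,8S)-7-[(3,4-dimethoxybenzyl)oxy]-8-[(4-methoxybenzyl)oxy]-1-oxaspiro[2.5]oct-5-en-4-ol
Conditions: n-Bu4NF, AcOH (1:1), THF, 0 °C to rt
Reagents that add atoms: none
Why: Fluoride-induced desilylation, buffered with acetic acid so that no free alkoxide is present, should liberate O5–H and allow the epoxy alcohol to be isolated before it rearranges.

Step 13
Reactants: 18 the spiro-epoxy alcohol with free O5–H
Product: 19 [(1S,2S,3R,6S)-3-[(3,4-dimethoxybenzyl)oxy]-2-[(4-methoxybenzyl)oxy]-7-oxabicyclo[4.1.0]hept-4-en-1-yl]methanol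
Conditions: NaH (1.1 equiv), THF, 0 °C to rt; aq. NH4Cl
Reagents that add atoms: none
Why: NaH turns O5–H, the only free hydroxyl, into the C5 alkoxide, which attacks the fully substituted C6 from the lower face, anti to the spiro C6–O bond (the two are trans-diaxial in the half-chair that keeps O1 and O2 equatorial); the C6–O5 bond forms as the spiro C6–O bond breaks, and the departing oxygen stays on C7 as the primary alkoxide. This is a Payne rearrangement of a 2,3-epoxy alcohol, a reaction type that also operates on 2,2-disubstituted oxiranes where the attacked carbon is fully substituted. The fused oxirane closes in the 3-exo-tet mode while the spiro ring opens. C6 is inverted stereospecifically by the SN2 geometry and C5 keeps its configuration, so the oxirane lies on the face of O2 and C7 moves to the face of O1. The step needs the migration to stop at the C5–C6 oxirane: the PMB ether on O1 rules out a second migration towards C1, the DMB ether on O2 rules out attack of O2 on C7, and the equilibrium should favour 19 because the oxirane gains a substituent and the alkoxide becomes primary.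

Step 14
Reactants: 19 the fused epoxy alcohol
Product: 20 (1S,2S,3R,6S)-1-(hydroxymethyl)-2-[(4-methoxybenzyl)oxy]-7-oxabicyclo[4.1.0]hept-4-en-3-ol
Conditions: DDQ (1.1 equiv), CH2Cl2/aq. NaH2PO4–Na2HPO4 buffer (pH 7), 0 °C
Reagents that add atoms: none
Why: Oxidative debenzylation by DDQ (hydride abstraction, then hydrolysis of the oxocarbenium ion) is faster for the more electron-rich 3,4-dimethoxybenzyl ether than for the PMB ether, so O2 should be freed while O1 stays capped.

Step 15
Reactants: 20 the diol
Product: 21 [(1S,2S,3R,6S)-3-(benzoyloxy)-2-[(4-methoxybenzyl)oxy]-7-oxabicyclo[4.1.0]hept-4-en-1-yl]methyl benzoate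
Conditions: BzCl (3 equiv), pyridine, DMAP (cat.), CH2Cl2, 0 °C to rt
Reagents that add atoms: benzoyl chloride, O=C(Cl)c1ccccc1
Why: DMAP-catalysed acylation installs both benzoates (primary O7 and allylic O2) in one operation, under conditions that leave the vinyl oxirane alone.

Step 16
Reactants: 21 the dibenzoate PMB ether
Product: 22 [(1R,2S,3R,6S)-3-(benzoyloxy)-2-hydroxy-7-oxabicyclo[4.1.0]hept-4-en-1-yl]methyl benzoate (same spatial arrangement as 21; the descriptor at C1 of the bicycle changes only because O–H replaces O–PMB)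
Conditions: DDQ (1.5 equiv), CH2Cl2/aq. NaH2PO4–Na2HPO4 buffer (pH 7), rt
Reagents that add atoms: none
Why: DDQ cleavage of the PMB ether is neutral and oxidative, so the esters, the alkene and the oxirane should survive and no acyl migration is provoked.

Step 17
Reactants: 22 the hydroxy dibenzoate
Product: 23 [(1S,2S,3R,6S)-2-(acetyloxy)-3-(benzoyloxy)-7-oxabicyclo[4.1.0]hept-4-en-1-yl]methyl benzoate (target)
Conditions: Ac2O, pyridine, DMAP (cat.), CH2Cl2, 0 °C to rt
Reagents that add atoms: acetic anhydride, CC(=O)OC(C)=O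
Why: DMAP-catalysed acetylation of the remaining hindered secondary hydroxyl O1 completes the ester pattern.

**Compound list**

1 | acrolein (prop-2-enal) | C=CC=O | starting material
2 | 2,3-dibromopropanal (racemic) | O=CC(Br)CBr | intermediate
3 | 2-bromoprop-2-enal | C=C(Br)C=O | intermediate
4 | vinylmagnesium bromide | C=C[Mg]Br | starting material
5 | racemic 2-bromopenta-1,4-dien-3-ol | C=CC(O)C(Br)=C | intermediate
6 | (3S)-2-bromopenta-1,4-dien-3-ol | C=C[C@H](O)C(Br)=C | intermediate
7 | {[(3S)-2-bromopenta-1,4-dien-3-yl]oxy}(tert-butyl)dimethylsilane | C=C[C@H](O[Si](C)(C)C(C)(C)C)C(Br)=C | intermediate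
8 | (2R)-but-3-ene-1,2-diol | OC[C@H](O)C=C | starting material
9 | (4R)-2-(3,4-dimethoxyphenyl)-4-ethenyl-1,3-dioxolane (acetal epimers) | C=C[C@@H]1COC(c2ccc(OC)c(OC)c2)O1 | intermediate
10 | (2R)-2-[(3,4-dimethoxybenzyl)oxy]but-3-en-1-ol | OC[C@H](OCc1ccc(OC)c(OC)c1)C=C | intermediate
11 | (2R)-2-[(3,4-dimethoxybenzyl)oxy]but-3-enal | O=C[C@H](OCc1ccc(OC)c(OC)c1)C=C | intermediate
12 | [(3S)-3-[(tert-butyldimethylsilyl)oxy]penta-1,4-dien-2-yl]lithium | C=C[C@H](O[Si](C)(C)C(C)(C)C)C([Li])=C | intermediate
13 | [(3S)-3-[(tert-butyldimethylsilyl)oxy]penta-1,4-dien-2-yl]magnesium bromide | C=C[C@H](O[Si](C)(C)C(C)(C)C)C([Mg]Br)=C | intermediate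
14 | (3R,4R,6S)-6-[(tert-butyldimethylsilyl)oxy]-3-[(3,4-dimethoxybenzyl)oxy]-5-methylideneocta-1,7-dien-4-ol | C=C[C@@H](OCc1ccc(OC)c(OC)c1)[C@H](O)C(=C)[C@@H](O[Si](C)(C)C(C)(C)C)C=C | intermediate
15 | (1R,2R,5S)-5-[(tert-butyldimethylsilyl)oxy]-2-[(3,4-dimethoxybenzyl)oxy]-6-methylidenecyclohex-3-en-1-ol | O[C@H]1[C@H](OCc2ccc(OC)c(OC)c2)C=C[C@H](O[Si](C)(C)C(C)(C)C)C1=C | intermediate
16 | (3S,4S,5R,8S)-8-[(tert-butyldimethylsilyl)oxy]-5-[(3,4-dimethoxybenzyl)oxy]-1-oxaspiro[2.5]oct-6-en-4-ol | O[C@H]1[C@H](OCc2ccc(OC)c(OC)c2)C=C[C@H](O[Si](C)(C)C(C)(C)C)[C@]13CO3 | intermediate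
17 | tert-butyl{[(3S,4S,7R,8S)-7-[(3,4-dimethoxybenzyl)oxy]-8-[(4-methoxybenzyl)oxy]-1-oxaspiro[2.5]oct-5-en-4-yl]oxy}dimethylsilane | COc1ccc(CO[C@H]2[C@H](OCc3ccc(OC)c(OC)c3)C=C[C@H](O[Si](C)(C)C(C)(C)C)[C@]24CO4)cc1 | intermediate
18 | (3R,4S,7R,8S)-7-[(3,4-dimethoxybenzyl)oxy]-8-[(4-methoxybenzyl)oxy]-1-oxaspiro[2.5]oct-5-en-4-ol | COc1ccc(CO[C@H]2[C@H](OCc3ccc(OC)c(OC)c3)C=C[C@H](O)[C@]24CO4)cc1 | intermediate
19 | [(1S,2S,3R,6S)-3-[(3,4-dimethoxybenzyl)oxy]-2-[(4-methoxybenzyl)oxy]-7-oxabicyclo[4.1.0]hept-4-en-1-yl]methanol | COc1ccc(CO[C@H]2[C@H](OCc3ccc(OC)c(OC)c3)C=C[C@@H]3O[C@@]32CO)cc1 | intermediate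
20 | (1S,2S,3R,6S)-1-(hydroxymethyl)-2-[(4-methoxybenzyl)oxy]-7-oxabicyclo[4.1.0]hept-4-en-3-ol | COc1ccc(CO[C@H]2[C@H](O)C=C[C@@H]3O[C@@]32CO)cc1 | intermediate
21 | [(1S,2S,3R,6S)-3-(benzoyloxy)-2-[(4-methoxybenzyl)oxy]-7-oxabicyclo[4.1.0]hept-4-en-1-yl]methyl benzoate | COc1ccc(CO[C@H]2[C@H](OC(=O)c3ccccc3)C=C[C@@H]3O[C@@]32COC(=O)c2ccccc2)cc1 | intermediate
22 | [(1R,2S,3R,6S)-3-(benzoyloxy)-2-hydroxy-7-oxabicyclo[4.1.0]hept-4-en-1-yl]methyl benzoate | O[C@H]1[C@H](OC(=O)c2ccccc2)C=C[C@@H]2O[C@@]21COC(=O)c1ccccc1 | intermediate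
23 | [(1S,2S,3R,6S)-2-(acetyloxy)-3-(benzoyloxy)-7-oxabicyclo[4.1.0]hept-4-en-1-yl]methyl benzoate | CC(=O)O[C@H]1[C@H](OC(=O)c2ccccc2)C=C[C@@H]2O[C@@]21COC(=O)c1ccccc1 | target

**Count and risks**

Total step count: 17. Longest linear sequence: 14 steps (steps 1–4 and 8–17); steps 5–7 form a 3-step branch.

The three steps most likely to fail:

1. Step 8. Chelation may be incomplete (competition by ether solvent or by the silyl ether oxygen), which would lower the facial selectivity at C1. The basic reagent may also erode the configuration of the aldehyde at C2 before it adds. The fallback sets out from 14 as it would then be obtained, in admixture with its C4 epimer, (3R,4S,6S)-6-[(tert-butyldimethylsilyl)oxy]-3-[(3,4-dimethoxybenzyl)oxy]-5-methylideneocta-1,7-dien-4-ol F1. The mixture is oxidised with Dess–Martin periodinane (NaHCO3, CH2Cl2, 0 °C) to the cross-conjugated ketone (3R,6S)-6-[(tert-butyldimethylsilyl)oxy]-3-[(3,4-dimethoxybenzyl)oxy]-5-methylideneocta-1,7-dien-4-one F2. This is reduced under reagent control by a Corey–Bakshi–Shibata reduction: catecholborane, (R)-2-methyl-CBS-oxazaborolidine, toluene, −78 °C, with the 1,1-disubstituted alkenyl group acting as the large substituent. The sequence comes back to the route at 14; C1 is then set by the catalyst and not by the chelate.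

2. Step 13. The rearrangement may stop at an equilibrium that still contains much spiro-epoxide, or the primary alkoxide may react further (oxetane formation, attack on the allylic oxirane). The fallback sets out from 15 and avoids the spiro-epoxide. O1 is etherified (NaH, 4-methoxybenzyl chloride, DMF) to tert-butyl{[(1S,4R,5R)-4-[(3,4-dimethoxybenzyl)oxy]-5-[(4-methoxybenzyl)oxy]-6-methylidenecyclohex-2-en-1-yl]oxy}dimethylsilane F3. Desilylation (n-Bu4NF, THF) gives (1S,4R,5R)-4-[(3,4-dimethoxybenzyl)oxy]-5-[(4-methoxybenzyl)oxy]-6-methylidenecyclohex-2-en-1-ol F4. A 1,3-transposition of the allylic alcohol (Ph3SiOReO3 cat., Et2O, −50 to 0 °C) moves the oxygen from C5 to C7 and the alkene into the ring, giving the conjugated dienyl carbinol [(5R,6R)-5-[(3,4-dimethoxybenzyl)oxy]-6-[(4-methoxybenzyl)oxy]cyclohexa-1,3-dien-1-yl]methanol F5. Epoxidation directed by O7–H (VO(acac)2, t-BuOOH, CH2Cl2) should oxidise the C5=C6 bond on the face away from the neighbouring O1 ether. The sequence comes back to the route at 19.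

3. Step 3. The terminal vinyl group is a slow substrate for the titanium tartrate, so discrimination between the enantiomers may be insufficient, or the bromoalkene of the wanted enantiomer may be oxidised slowly. The fallback sets out from 5 and replaces enantiomer resolution by diastereomer separation. Racemic 5 is silylated (TBSCl, imidazole, DMF) to racemic [(2-bromopenta-1,4-dien-3-yl)oxy](tert-butyl)dimethylsilane F6. This is coupled with enantiopure 11 under the conditions of step 8. The unwanted C6 epimer, (3R,4R,6R)-6-[(tert-butyldimethylsilyl)oxy]-3-[(3,4-dimethoxybenzyl)oxy]-5-methylideneocta-1,7-dien-4-ol F7, is removed by chromatography. The sequence comes back to the route at 14.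

Further compounds

F1 | step 8 | (3R,4S,6S)-6-[(tert-butyldimethylsilyl)oxy]-3-[(3,4-dimethoxybenzyl)oxy]-5-methylideneocta-1,7-dien-4-ol | C=C[C@@H](OCc1ccc(OC)c(OC)c1)[C@@H](O)C(=C)[C@@H](O[Si](C)(C)C(C)(C)C)C=C
F2 | step 8 | (3R,6S)-6-[(tert-butyldimethylsilyl)oxy]-3-[(3,4-dimethoxybenzyl)oxy]-5-methylideneocta-1,7-dien-4-one | C=C[C@@H](OCc1ccc(OC)c(OC)c1)C(=O)C(=C)[C@@H](O[Si](C)(C)C(C)(C)C)C=C
F3 | step 13 | tert-butyl{[(1S,4R,5R)-4-[(3,4-dimethoxybenzyl)oxy]-5-[(4-methoxybenzyl)oxy]-6-methylidenecyclohex-2-en-1-yl]oxy}dimethylsilane | COc1ccc(CO[C@H]2[C@H](OCc3ccc(OC)c(OC)c3)C=C[C@H](O[Si](C)(C)C(C)(C)C)C2=C)cc1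
F4 | step 13 | (1S,4R,5R)-4-[(3,4-dimethoxybenzyl)oxy]-5-[(4-methoxybenzyl)oxy]-6-methylidenecyclohex-2-en-1-ol | COc1ccc(CO[C@H]2[C@H](OCc3ccc(OC)c(OC)c3)C=C[C@H](O)C2=C)cc1
F5 | step 13 | [(5R,6R)-5-[(3,4-dimethoxybenzyl)oxy]-6-[(4-methoxybenzyl)oxy]cyclohexa-1,3-dien-1-yl]methanol | COc1ccc(CO[C@H]2[C@H](OCc3ccc(OC)c(OC)c3)C=CC=C2CO)cc1
F6 | step 3 | racemic [(2-bromopenta-1,4-dien-3-yl)oxy](tert-butyl)dimethylsilane | C=CC(O[Si](C)(C)C(C)(C)C)C(Br)=C
F7 | step 3 | (3R,4R,6R)-6-[(tert-butyldimethylsilyl)oxy]-3-[(3,4-dimethoxybenzyl)oxy]-5-methylideneocta-1,7-dien-4-ol | C=C[C@@H](OCc1ccc(OC)c(OC)c1)[C@H](O)C(=C)[C@H](O[Si](C)(C)C(C)(C)C)C=C
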